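The flavone is cut at the C4 carbonyl of ring C, a ketone carbon held between C4a of ring A and C3, which can therefore enter as carbon monoxide. One palladium-catalysed carbonylative Sonogashira coupling makes C4a–C4 and C4–C3 at once, joining 4-ethynylanisole to a fully oxygenated ring A iodide, 3-(benzyloxy)-6-iodo-1,2,4,5-tetramethoxybenzene, in which iodine lies between two equivalent methoxy groups and the future 7-hydroxyl is masked as a benzyl ether. The resulting ynone is closed to ring C by demethylative iodocyclisation, which can occur in one sense only and leaves iodine at C3 for the 3-methoxy group; hydrogenolysis ends the route.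

Key step: step 5

Assumption: the target is read as 7-hydroxy-3,5,6,8-tetramethoxy-2-(4-methoxyphenyl)-4H-chromen-4-one with the usual flavone numbering (O1, C2, C3, C4, C4a, C5 to C8, C8a; ring A the benzo ring, ring C the pyranone, ring B the 4-methoxyphenyl group); it has no stereocentre.

Step 1
Reactants: 1 2,6-dimethoxyphenol (syringol)
Product: 2 2-(benzyloxy)-1,3-dimethoxybenzene
Conditions: BnBr (1.1 equiv), K2CO3 (1.5 equiv), DMF, 60 °C
Reagents that add atoms: benzyl bromide, BrCc1ccccc1
Why: Williamson ether synthesis, in which the phenoxide displaces bromide from the unhindered benzylic carbon and the benzyl ether later steers bromination away from the position para to oxygen.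

Step 2
Reactants: 2 2-(benzyloxy)-1,3-dimethoxybenzene
Product: 3 3-(benzyloxy)-1,5-dibromo-2,4-dimethoxybenzene
Conditions: NBS (2.2 equiv), MeCN, 0 °C to 40 °C, dark
Reagents that add atoms: N-bromosuccinimide, O=C1CCC(=O)N1Br
Why: Electrophilic aromatic bromination should go twice at the two equivalent positions that are each ortho to one methoxy group and para to the other, because the central benzyloxy group is flanked on both sides, twisted out of conjugation and so activates its own para position only weakly.

Step 3
Reactants: 3 3-(benzyloxy)-1,5-dibromo-2,4-dimethoxybenzene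
Product: 4 3-(benzyloxy)-1,2,4,5-tetramethoxybenzene
Conditions: NaOMe (30% in MeOH, excess), CuBr (20 mol%), DMF, 110 °C
Reagents that add atoms: sodium methoxide, [Na+].[O-]C
Why: Ullmann-type copper-catalysed methoxylation replaces both aryl bromides by methoxide, and the benzyl ether and methyl ethers are inert to methoxide.

Step 4
Reactants: 4 3-(benzyloxy)-1,2,4,5-tetramethoxybenzene
Product: 5 3-(benzyloxy)-6-iodo-1,2,4,5-tetramethoxybenzene
Conditions: NIS (1.1 equiv), TFA (10 mol%), MeCN, 0 °C to rt, dark
Reagents that add atoms: N-iodosuccinimide, O=C1CCC(=O)N1I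
Why: Electrophilic aromatic iodination can only take the single free position of the pentaoxygenated ring, which lies between two methoxy groups and is far more nucleophilic than the benzyl phenyl ring.

Step 5
Reactants: 5 3-(benzyloxy)-6-iodo-1,2,4,5-tetramethoxybenzene; 6 4-ethynylanisole; 7 carbon monoxide
Product: 8 1-[4-(benzyloxy)-2,3,5,6-tetramethoxyphenyl]-3-(4-methoxyphenyl)prop-2-yn-1-one
Conditions: PdCl2(PPh3)2 (5 mol%), Et3N (3 equiv), CO (1–5 bar), THF, 50 °C, no copper salt
Reagents that add atoms: none
Why: PdCl2(PPh3)2, a divalent palladium precatalyst, is reduced in the flask to zerovalent palladium, which inserts into the C–I bond of 5; CO then coordinates and migratory insertion gives an aroylpalladium iodide, forming C4a–C4. Triethylamine deprotonates alkyne 6 bound to this acyl complex, and reductive elimination from the aroyl(alkynyl)palladium species forms C4–C3 and returns zerovalent palladium. The closest known reaction type is the carbonylative Sonogashira coupling of aryl iodides with terminal alkynes to alkynyl ketones. No ring is closed and no stereocentre is created. The selectivity needed is acylation over direct aryl–alkynyl coupling: the two methoxy groups flanking the palladium-bearing carbon crowd the arylpalladium species, which slows alkyne transfer to it and favours the strain-relieving migration onto CO, and leaving out copper removes the fast acetylide transmetallation that could intercept it before insertion. Because ring A of 5 has a mirror plane through the C–I and C–OBn carbons, only one ynone can form.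

Step 6
Reactants: 8 1-[4-(benzyloxy)-2,3,5,6-tetramethoxyphenyl]-3-(4-methoxyphenyl)prop-2-yn-1-one
Product: 10 7-(benzyloxy)-3-iodo-5,6,8-trimethoxy-2-(4-methoxyphenyl)-4H-chromen-4-one, via O-methyl chromenylium chloride 9 (not isolated)
Conditions: ICl (1.5 equiv), CH2Cl2, −78 °C to rt; aq. Na2S2O3 work-up
Reagents that add atoms: iodine monochloride, ICl
Why: In this electrophilic iodocyclisation, iodonium activation of the alkyne lets one of the two equivalent ortho methoxy oxygens attack the anisyl-bearing carbon in a 6-endo-dig closure of ring C, and chloride then removes the methyl group of oxonium 9 by SN2 displacement, so that a single 3-iodoflavone can result.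

Step 7
Reactants: 10 7-(benzyloxy)-3-iodo-5,6,8-trimethoxy-2-(4-methoxyphenyl)-4H-chromen-4-one
Product: 11 7-(benzyloxy)-3,5,6,8-tetramethoxy-2-(4-methoxyphenyl)-4H-chromen-4-one
Conditions: CuI (20 mol%), 1,10-phenanthroline (40 mol%), Cs2CO3 (2 equiv), MeOH/toluene, 100 °C, sealed tube
Reagents that add atoms: methanol, CO
Why: Ullmann-type copper-catalysed C–O coupling of a vinylic iodide with an aliphatic alcohol should engage the C3–I bond of the iodoenone through the monovalent copper methoxide–phenanthroline complex, while carbonate keeps free methoxide low enough to spare the pyranone ring.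

Step 8
Reactants: 11 7-(benzyloxy)-3,5,6,8-tetramethoxy-2-(4-methoxyphenyl)-4H-chromen-4-one
Product: 12 7-hydroxy-3,5,6,8-tetramethoxy-2-(4-methoxyphenyl)-4H-chromen-4-one
Conditions: H2 (1 atm), 10% Pd/C, EtOAc/MeOH, rt
Reagents that add atoms: none
Why: Catalytic hydrogenolysis of the aryl benzyl ether frees the 7-hydroxyl, while the tetrasubstituted, donor-substituted C2–C3 double bond and the methyl ethers should be inert at 1 atm and room temperature.

Compound list
1 | 2,6-dimethoxyphenol (syringol) | COc1cccc(OC)c1O | starting material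
2 | 2-(benzyloxy)-1,3-dimethoxybenzene | COc1cccc(OC)c1OCc1ccccc1 | intermediate
3 | 3-(benzyloxy)-1,5-dibromo-2,4-dimethoxybenzene | COc1c(Br)cc(Br)c(OC)c1OCc1ccccc1 | intermediate
4 | 3-(benzyloxy)-1,2,4,5-tetramethoxybenzene | COc1cc(OC)c(OC)c(OCc2ccccc2)c1OC | intermediate
5 | 3-(benzyloxy)-6-iodo-1,2,4,5-tetramethoxybenzene | COc1c(I)c(OC)c(OC)c(OCc2ccccc2)c1OC | intermediate
6 | 4-ethynylanisole | C#Cc1ccc(OC)cc1 | starting material
7 | carbon monoxide | [C-]#[O+] | starting material
8 | 1-[4-(benzyloxy)-2,3,5,6-tetramethoxyphenyl]-3-(4-methoxyphenyl)prop-2-yn-1-one | COc1ccc(C#CC(=O)c2c(OC)c(OC)c(OCc3ccccc3)c(OC)c2OC)cc1 | intermediate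
9 | 7-(benzyloxy)-3-iodo-5,6,8-trimethoxy-2-(4-methoxyphenyl)-1-methyl-4-oxo-4H-chromen-1-ium chloride | C[O+]1C(c2ccc(OC)cc2)=C(I)C(=O)c2c(OC)c(OC)c(OCc3ccccc3)c(OC)c21.[Cl-] | intermediate
10 | 7-(benzyloxy)-3-iodo-5,6,8-trimethoxy-2-(4-methoxyphenyl)-4H-chromen-4-one | COc1ccc(-c2oc3c(OC)c(OCc4ccccc4)c(OC)c(OC)c3c(=O)c2I)cc1 | intermediate
11 | 7-(benzyloxy)-3,5,6,8-tetramethoxy-2-(4-methoxyphenyl)-4H-chromen-4-one | COc1ccc(-c2oc3c(OC)c(OCc4ccccc4)c(OC)c(OC)c3c(=O)c2OC)cc1 | intermediate
12 | 7-hydroxy-3,5,6,8-tetramethoxy-2-(4-methoxyphenyl)-4H-chromen-4-one | COc1ccc(-c2oc3c(OC)c(O)c(OC)c(OC)c3c(=O)c2OC)cc1 | target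

Total step count: 8 steps.
Longest linear sequence: 8 steps, from 1 to 12; 6 and 7 are used as purchased.

Steps most likely to fail

Step 5. Oxidative addition into the electron-rich, doubly ortho-substituted C–I bond may be slow, and alkyne transfer may then precede CO insertion (direct coupling) or the alkyne may be consumed by homocoupling. The fallback sets out from 5 and builds the ketone by stepwise carbonyl chemistry. Iodine–lithium exchange (n-BuLi, THF, −78 °C) would give [4-(benzyloxy)-2,3,5,6-tetramethoxyphenyl]lithium F1, and a DMF quench would give 4-(benzyloxy)-2,3,5,6-tetramethoxybenzaldehyde F2. Addition of lithium (4-methoxyphenyl)acetylide F3, made from 6 with n-BuLi in THF at −78 °C, would give racemic 1-[4-(benzyloxy)-2,3,5,6-tetramethoxyphenyl]-3-(4-methoxyphenyl)prop-2-yn-1-ol F4. Oxidation with MnO2 (CH2Cl2, rt) removes the carbinol stereocentre and comes back to the route at 8.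

Step 7. Reductive loss of iodine at C3 by hydride transfer from the copper methoxide, or addition of methoxide at C2 with opening of ring C, may compete with C–O coupling. The fallback sets out from 10 and installs oxygen through boron. Iodine–magnesium exchange (iPrMgCl·LiCl, THF, −40 °C) would give chloro[7-(benzyloxy)-5,6,8-trimethoxy-2-(4-methoxyphenyl)-4-oxo-4H-chromen-3-yl]magnesium F5, trapped with B(OMe)3 as dimethyl [7-(benzyloxy)-5,6,8-trimethoxy-2-(4-methoxyphenyl)-4-oxo-4H-chromen-3-yl]boronate F6. Oxidation in the same flask (30% H2O2, AcOH, 0 °C) would give 7-(benzyloxy)-3-hydroxy-5,6,8-trimethoxy-2-(4-methoxyphenyl)-4H-chromen-4-one F7. O-Methylation (MeI, K2CO3, acetone, reflux) comes back to the route at 11.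

Step 3. The second substitution may stall, and bromine may be lost reductively under the hot copper–methoxide conditions, giving under-methoxylated arenes that are hard to separate. The fallback sets out from 3 and forms the C–O bonds as phenols first. Palladium-catalysed double hydroxylation (Pd2(dba)3, tBuXPhos, KOH, 1,4-dioxane/H2O, 100 °C, under argon) would give 5-(benzyloxy)-4,6-dimethoxybenzene-1,3-diol F8. Exhaustive O-methylation (MeI, K2CO3, acetone, reflux) comes back to the route at 4.

Further compounds
F1 | step 5 | [4-(benzyloxy)-2,3,5,6-tetramethoxyphenyl]lithium | COc1c([Li])c(OC)c(OC)c(OCc2ccccc2)c1OC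
F2 | step 5 | 4-(benzyloxy)-2,3,5,6-tetramethoxybenzaldehyde | COc1c(C=O)c(OC)c(OC)c(OCc2ccccc2)c1OC
F3 | step 5 | lithium (4-methoxyphenyl)acetylide | [Li]C#Cc1ccc(OC)cc1
F4 | step 5 | 1-[4-(benzyloxy)-2,3,5,6-tetramethoxyphenyl]-3-(4-methoxyphenyl)prop-2-yn-1-ol (racemic) | COc1ccc(C#CC(O)c2c(OC)c(OC)c(OCc3ccccc3)c(OC)c2OC)cc1
F5 | step 7 | chloro[7-(benzyloxy)-5,6,8-trimethoxy-2-(4-methoxyphenyl)-4-oxo-4H-chromen-3-yl]magnesium | COc1ccc(-c2oc3c(OC)c(OCc4ccccc4)c(OC)c(OC)c3c(=O)c2[Mg]Cl)cc1
F6 | step 7 | dimethyl [7-(benzyloxy)-5,6,8-trimethoxy-2-(4-methoxyphenyl)-4-oxo-4H-chromen-3-yl]boronate | COc1ccc(-c2oc3c(OC)c(OCc4ccccc4)c(OC)c(OC)c3c(=O)c2B(OC)OC)cc1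
F7 | step 7 | 7-(benzyloxy)-3-hydroxy-5,6,8-trimethoxy-2-(4-methoxyphenyl)-4H-chromen-4-one | COc1ccc(-c2oc3c(OC)c(OCc4ccccc4)c(OC)c(OC)c3c(=O)c2O)cc1
F8 | step 3 | 5-(benzyloxy)-4,6-dimethoxybenzene-1,3-diol | COc1c(O)cc(O)c(OC)c1OCc1ccccc1
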